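In a one-step world there is no intermediate to watch: what leaves the starting complex appears as product. This flask has three steps in a row, so you must ask how much stands on the way. Each exchange frees leaving ligand, which is carried off, and starting complex can also take complex with two exchanged into side product.

| flask | starting complex | incoming ligand | leaving ligand | remark | time |
|---|---|---|---|---|---|
| maple | 0.0050 M | 4 mM | 10 mM | run made earlier |  |
| alder | 0.0050 M | 18 mM | 10 mM | run made earlier |  |
| Tuesday's | 0.0050 M | 6.00 mM | 10.0 mM |  | 12 min |
| Wednesday's | 0.0050 M | 15.0 mM | 10.0 mM |  | 12 min |
| Friday's | 0.0050 M | 20.0 mM | 10.0 mM |  | 12 min |

| run | time / min | complex with two exchanged / % | complex with three exchanged / % | starting complex / % |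
|---|---|---|---|---|
| maple | 1.33 | 0 | 1.1 | 73.4 |
| maple | 2.50 | 0.7 | 1.6 | 66.4 |
| maple | 4.00 | 0 | 1.9 | 55.6 |
| maple | 5.00 | 1.5 | 1.6 | 53.1 |
| maple | 6.00 | 0 | 0.9 | 48.1 |
| maple | 8.00 | 1.6 | 2.5 | 42.6 |
| alder | 0.417 | 1.6 | 2.5 | 48.1 |
| alder | 1.33 | 4.1 | 12.2 | 35.3 |
| alder | 2.50 | 5.2 | 20.4 | 25.1 |
| alder | 4.00 | 6.0 | 29.8 | 15.4 |
| alder | 5.00 | 4.2 | 37.4 | 10.4 |
| alder | 6.00 | 5.9 | 43.0 | 9.6 |
| alder | 8.00 | 5.1 | 52.6 | 6.2 |

(readings scatter by 1 percentage point)
- percent here means starting complex units held: one side product counts as two
- the earlier runs were read with a standard deviation of 1 percentage point
- steps thought possible: starting complex + incoming ligand <-> leaving ligand + complex with one exchanged; leaving ligand -> by-product carried off; starting complex + complex with two exchanged -> side product; complex with one exchanged + incoming ligand <-> leaving ligand + complex with two exchanged; complex with two exchanged + incoming ligand <-> leaving ligand + complex with three exchanged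
- which of these holds the largest part of the starting complex at the end of Tuesday's (complex with two exchanged / complex with one exchanged / complex with three exchanged / starting complex)
- which of these holds the largest part of the starting complex at the end of Wednesday's (complex with two exchanged / complex with one exchanged / complex with three exchanged / starting complex)
- which of these holds the largest part of the starting complex at the end of Friday's (complex with two exchanged / complex with one exchanged / complex with three exchanged / starting complex)
- how much complex with two exchanged is there at the end of Friday's, in percent of the starting complex charged

Look at the alder run. Complex with three exchanged reaches 52.6% at 8.00 min. Yet its one way in runs through complex with two exchanged, whose highest reading is 6.0%.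

You clear this up by counting turnovers. From 1.33 min to 6.00 min, [complex with three exchanged] climbs by 0.0660 /min of the charge. Divide the standing pool by that flow and you get the hold-up time, 0.910 min, the net time a unit spends in the pool. It is a reading, with a scatter of 1 percentage point on the pool. So the pool turned over about 8.79 times by the last reading. It is a small, quasi-steady intermediate.

Since 12 min is long against the hold-up time, the pool can follow the flow. My reckoning for Friday's takes the alder run's late flow, 0.0480 /min, already slower. Multiplied by the hold-up time, that gives my estimate of 4.37%. It is no bound: it rests on one scattered reading of the pool, taken in the alder run at another charge of incoming ligand.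

The forecast names complex with one exchanged for Tuesday's, complex with three exchanged for Wednesday's, complex with three exchanged for Friday's, and 3.3%, less than my estimate. Its ground: “The second exchange is slow (about 0.015 /mM/min). The third is fast (about 0.12 /mM/min)”.

    starting complex + incoming ligand ⇌ leaving ligand + complex with one exchanged (K = 0.670, k = 8.60 /M/s)
    leaving ligand → by-product carried off (k = 0.00990 /s)
    starting complex + complex with two exchanged → side product (k = 4.30 /M/s)
    complex with one exchanged + incoming ligand ⇌ leaving ligand + complex with two exchanged (K = 0.390, k = 0.400 /M/s)
    complex with two exchanged + incoming ligand ⇌ leaving ligand + complex with three exchanged (K = 1.70, k = 26.0 /M/s)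

The flasks give complex with one exchanged, complex with three exchanged and complex with three exchanged, and Friday's holds 2.76%, within the forecast's margin. The hold-up time times the second-half climb gives 3.14% on Friday's, and 2.79% on Wednesday's, which ends at 3.70%. At 12.0 min, Friday's complex with two exchanged goes forward to complex with three exchanged 980 times as fast as into side product, counting the forward rate alone. Charged with 0.020 M of starting complex, the neighbour of Friday's ends with side product ahead, at 56.5%.

The earlier runs and the new flask are simulated with constants of no real substance, and the scatter is random.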